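**Plan**

1. Numbering: C1 lactone C=O, C2 CH2, C3 peroxy CH, C4 quaternary C–O(lactone), C5 ring CH2, C6 quaternary peroxy C, C7–C16 the chain ending in the styryl diene. Dihydrodioxine names use the same ring locants.
2. Retrosynthetic cuts, in order: C13=C14 (cinnamyl phosphonate olefination); O–C4 of the lactone (iodolactonisation onto a C4=C5 alkene, then C5–I to C5–H); C4=C5 (ring-closing metathesis); C3–O of the peroxide (SN2 by a C6 hydroperoxide); C6–O (epoxide perhydrolysis); C7–C8 (Grignard/epoxide coupling).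
3. Enabling feature: in the 1,2-dioxane ring O–O–C3–C4–C5–C6, C4–C5 is the one carbon–carbon bond that can be a ring alkene, because C3 and C6 carry the peroxide oxygens and C6 is quaternary. C4 is also where the lactone oxygen must enter. The ring is therefore made as a 4,6-dimethyl-3,6-dihydro-1,2-dioxine from an acyclic C6–O–O–C3 peroxide with a vinyl group on C6 and an isopropenyl group on C3.
4. Forward order: the chain is joined to C6 first; the acyclic peroxide is assembled; metathesis closes the dioxine (ring 1); C1 is raised to the acid and the γ-lactone is closed (ring 2); the diene is made last, since it would not survive the metathesis or the radical step.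
5. Stereochemistry: C6 from (S)-2-methylglycidol, inverted once in the perhydrolysis; C3 from a Sharpless-resolved (S)-allylic alcohol, inverted once in the peroxide alkylation; C4 relayed from C3 by the cis-fused iodolactonisation; 13E from the olefination, 15E from the reagent.
6. C1 is carried as a silyl ether, not an ester, up to the dihydrodioxine, so that no β-sulfonyloxy or β-peroxy carbonyl compound meets base before the lactone exists.

Key step: step 11

Remark: the copper-catalysed Grignard reagent is taken to open glycidyl tosylate 4 at the epoxide CH2 and not to displace the neopentyl tosylate, which is why (S)-2-methylglycidol is the correct enantiomer.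

**Route**

Step 1
Reactants: 1 6-bromohexan-1-ol
Product: 2 [(6-bromohexyl)oxy](tert-butyl)diphenylsilane
Conditions: TBDPSCl, imidazole, CH2Cl2, 0 °C → rt
Reagents that add atoms: tert-butyl(chloro)diphenylsilane (TBDPSCl), CC(C)(C)[Si](Cl)(c1ccccc1)c1ccccc1
Why: Imidazole-mediated silylation of a primary alcohol gives a TBDPS ether that tolerates Grignard formation, the acidic perhydrolysis and the later selective TBS cleavage.

Step 2
Reactants: 3 (S)-2-methylglycidol
Product: 4 [(2R)-2-methyloxiran-2-yl]methyl 4-methylbenzenesulfonate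
Conditions: TsCl, Et3N, DMAP (cat.), CH2Cl2, 0 °C
Reagents that add atoms: 4-toluenesulfonyl chloride (TsCl), Cc1ccc(cc1)S(Cl)(=O)=O
Why: O-Sulfonylation of the primary alcohol leaves the quaternary centre untouched (the descriptor changes from S to R only because CH2OTs outranks the ring CH2) and prepares the hydroxymethyl carbon to become the new epoxide carbon.

Step 3
Reactants: 2 [(6-bromohexyl)oxy](tert-butyl)diphenylsilane, 4 [(2R)-2-methyloxiran-2-yl]methyl 4-methylbenzenesulfonate
Product: 7 (2R)-2-{7-[(tert-butyldiphenylsilyl)oxy]heptyl}-2-methyloxirane, via Grignard reagent 5 (not isolated), via hydroxy tosylate 6 (not isolated)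
Conditions: 2, Mg, THF, rt; add to 4, CuI (10 mol%), THF, −40 → −20 °C, aq NH4Cl; crude, K2CO3, MeOH, rt
Reagents that add atoms: none
Why: Copper-catalysed Grignard opening of the glycidyl sulfonate at the unhindered epoxide CH2 forms C7–C8, and the tertiary alkoxide then displaces the tosylate (3-exo-tet) so that the epoxide is re-formed on the former hydroxymethyl carbon with the quaternary centre untouched, giving the (R)-epoxide.

Step 4
Reactants: 7 (2R)-2-{7-[(tert-butyldiphenylsilyl)oxy]heptyl}-2-methyloxirane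
Product: 8 (2S)-9-[(tert-butyldiphenylsilyl)oxy]-2-hydroperoxy-2-methylnonan-1-ol
Conditions: anhydrous H2O2 in Et2O (excess), phosphomolybdic acid (3 mol%), rt
Reagents that add atoms: hydrogen peroxide, OO
Why: Molybdenum(VI)-catalysed perhydrolysis of a 2,2-disubstituted epoxide delivers H2O2 to the tertiary carbon anti to the departing oxygen (borderline SN2), so C6 is inverted to the (S)-hydroperoxide while the primary carbon keeps the hydroxyl; any C6 epimer would become a separable diastereomer after step 8.

Step 5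
Reactants: 9 3-[(tert-butyldimethylsilyl)oxy]propanal, 10 isopropenylmagnesium bromide
Product: 11 rac-1-[(tert-butyldimethylsilyl)oxy]-4-methylpent-4-en-3-ol
Conditions: THF, −78 → 0 °C; aq NH4Cl
Reagents that add atoms: none
Why: 1,2-Addition of an alkenyl Grignard reagent to the aldehyde assembles C1–C4 with the C4 methyl group in one operation, the carbinol being formed as a racemate that the next step resolves.

Step 6
Reactants: 11 rac-1-[(tert-butyldimethylsilyl)oxy]-4-methylpent-4-en-3-ol
Product: 12 (3S)-1-[(tert-butyldimethylsilyl)oxy]-4-methylpent-4-en-3-ol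
Conditions: Ti(OiPr)4 (0.2 equiv), D-(−)-diisopropyl tartrate (0.25 equiv), t-BuOOH (0.6 equiv), 4 Å MS, CH2Cl2, −20 °C
Reagents that add atoms: none
Why: In the Sharpless kinetic resolution with the D-(−)-tartrate the (R)-carbinol is epoxidised much faster, so the (S)-alcohol should be recovered unchanged and provides the C3 precursor stereocentre.

Step 7
Reactants: 12 (3S)-1-[(tert-butyldimethylsilyl)oxy]-4-methylpent-4-en-3-ol
Product: 13 (3S)-1-[(tert-butyldimethylsilyl)oxy]-4-methylpent-4-en-3-yl methanesulfonate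
Conditions: MsCl, Et3N, CH2Cl2, −20 °C; used crude at once
Reagents that add atoms: methanesulfonyl chloride (MsCl), CS(Cl)(=O)=O
Why: Mesylation at oxygen does not touch the C–O bond, so the (S) configuration is retained in an allylic leaving group that is not β to a carbonyl and cannot eliminate by E1cB.

Step 8
Reactants: 8 (2S)-9-[(tert-butyldiphenylsilyl)oxy]-2-hydroperoxy-2-methylnonan-1-ol, 13 (3S)-1-[(tert-butyldimethylsilyl)oxy]-4-methylpent-4-en-3-yl methanesulfonate
Product: 14 (2S)-2-({(3R)-1-[(tert-butyldimethylsilyl)oxy]-4-methylpent-4-en-3-yl}peroxy)-9-[(tert-butyldiphenylsilyl)oxy]-2-methylnonan-1-ol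
Conditions: CsOH·H2O (0.95 equiv), 13 (1.3 equiv), DMF, 0 °C
Reagents that add atoms: none
Why: In this Williamson-type hydroperoxide alkylation the cesium peroxide (the OOH is far more acidic than the primary OH, and base is the limiting reagent) is an α-effect nucleophile that displaces the secondary mesylate by SN2 with inversion, turning (3S)-13 into the (3R)-peroxide with C6 untouched.

Step 9
Reactants: 14 (2S)-2-({(3R)-1-[(tert-butyldimethylsilyl)oxy]-4-methylpent-4-en-3-yl}peroxy)-9-[(tert-butyldiphenylsilyl)oxy]-2-methylnonan-1-ol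
Product: 15 (2S)-2-({(3R)-1-[(tert-butyldimethylsilyl)oxy]-4-methylpent-4-en-3-yl}peroxy)-9-[(tert-butyldiphenylsilyl)oxy]-2-methylnonanal
Conditions: Dess–Martin periodinane, CH2Cl2, 0 °C → rt
Reagents that add atoms: none
Why: Dess–Martin oxidation of the neopentyl primary alcohol is neutral and non-reducing, which dialkyl peroxides and both silyl ethers tolerate, and the α-peroxy aldehyde has a quaternary α-carbon that cannot epimerise.

Step 10
Reactants: 15 (2S)-2-({(3R)-1-[(tert-butyldimethylsilyl)oxy]-4-methylpent-4-en-3-yl}peroxy)-9-[(tert-butyldiphenylsilyl)oxy]-2-methylnonanal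
Product: 16 (3S)-3-({(3R)-1-[(tert-butyldimethylsilyl)oxy]-4-methylpent-4-en-3-yl}peroxy)-10-[(tert-butyldiphenylsilyl)oxy]-3-methyldec-1-ene
Conditions: Ph3PCH3Br (1.6 equiv), KHMDS (1.5 equiv), THF, 0 °C; then 15, −78 → 0 °C
Reagents that add atoms: methyltriphenylphosphonium bromide (as its ylide), C[P+](c1ccccc1)(c1ccccc1)c1ccccc1.[Br-]
Why: Wittig methylenation with the preformed non-stabilised ylide converts the non-enolisable aldehyde into the C6 vinyl group at low temperature, where a hindered dialkyl peroxide should not be reduced by the phosphorus reagent and no free amide base remains.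

Step 11
Reactants: 16 (3S)-3-({(3R)-1-[(tert-butyldimethylsilyl)oxy]-4-methylpent-4-en-3-yl}peroxy)-10-[(tert-butyldiphenylsilyl)oxy]-3-methyldec-1-ene
Product: 17 (3R,6S)-3-{2-[(tert-butyldimethylsilyl)oxy]ethyl}-6-{7-[(tert-butyldiphenylsilyl)oxy]heptyl}-4,6-dimethyl-3,6-dihydro-1,2-dioxine
Conditions: Grubbs second-generation catalyst (10 mol%, two portions), CH2Cl2 (0.005 M), 40 °C
Reagents that add atoms: none
Why: The Ru benzylidene first exchanges onto the monosubstituted C6 vinyl group to give a C5 alkylidene, which adds across the 1,1-disubstituted C3 isopropenyl alkene in an intramolecular [2+2] and cycloreverts to release ethylene and form the trisubstituted C4=C5 bond. The closest known reaction type is the ring-closing metathesis of bis-allylic dialkyl peroxides to 3,6-dihydro-1,2-dioxines with second-generation Ru carbenes, in which an O–O bond without a free OOH survives the catalyst. The six-membered ring is closed at the C4–C5 carbon–carbon bond through a ruthenacyclobutane spanning the peroxide tether, the O–O bond being carried in intact. No stereocentre is created, and C3 and C6 are not at risk because C6 is quaternary and the C3–H is not touched under neutral conditions. The step needs chemoselectivity for cyclisation over cross-metathesis and over O–O cleavage: high dilution, the gem-disubstituted C6 and the six-membered ring size favour cyclisation, and with the chain end and C1 held as silyl ethers the catalyst has no other alkene to engage.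

Step 12
Reactants: 17 (3R,6S)-3-{2-[(tert-butyldimethylsilyl)oxy]ethyl}-6-{7-[(tert-butyldiphenylsilyl)oxy]heptyl}-4,6-dimethyl-3,6-dihydro-1,2-dioxine
Product: 18 2-[(3R,6S)-6-{7-[(tert-butyldiphenylsilyl)oxy]heptyl}-4,6-dimethyl-3,6-dihydro-1,2-dioxin-3-yl]ethan-1-ol
Conditions: CSA (10 mol%), MeOH/CH2Cl2 (1:1), 0 °C
Reagents that add atoms: none
Why: Acid-catalysed methanolysis removes a primary TBS ether far faster than a primary TBDPS ether, so the C1 hydroxyl is unmasked selectively under non-basic conditions that cannot trigger Kornblum–DeLaMare opening at the allylic C3–H.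

Step 13
Reactants: 18 2-[(3R,6S)-6-{7-[(tert-butyldiphenylsilyl)oxy]heptyl}-4,6-dimethyl-3,6-dihydro-1,2-dioxin-3-yl]ethan-1-ol
Product: 20 2-[(3R,6S)-6-{7-[(tert-butyldiphenylsilyl)oxy]heptyl}-4,6-dimethyl-3,6-dihydro-1,2-dioxin-3-yl]acetic acid, via dioxinyl acetaldehyde 19 (not isolated)
Conditions: TEMPO (0.2 equiv), PhI(OAc)2 (2.5 equiv), MeCN/H2O (1:1), rt
Reagents that add atoms: water, O
Why: The TEMPO/PhI(OAc)2 oxidation in aqueous acetonitrile takes the primary alcohol through the aldehyde and its hydrate to the carboxylic acid without base or reductant, so the dialkyl peroxide, the trisubstituted alkene and the TBDPS ether should be left alone.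

Step 14
Reactants: 20 2-[(3R,6S)-6-{7-[(tert-butyldiphenylsilyl)oxy]heptyl}-4,6-dimethyl-3,6-dihydro-1,2-dioxin-3-yl]acetic acid
Product: 21 (1R,4S,5R,6S)-4-{7-[(tert-butyldiphenylsilyl)oxy]heptyl}-5-iodo-4,6-dimethyl-2,3,7-trioxabicyclo[4.3.0]nonan-8-one
Conditions: I2 (3 equiv), NaHCO3, MeCN, 0 °C, dark
Reagents that add atoms: iodine, II
Why: In this iodolactonisation the iodonium ion forms on the ring face opposite the C3 acetic acid arm and the carboxylate opens it at the tertiary C4 (Markovnikov, 5-exo) from its own face, so the γ-lactone is necessarily cis-fused, the C4 configuration is dictated by C3, and iodine sits on C5 trans to the new C–O bond.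

Step 15
Reactants: 21 (1R,4S,5R,6S)-4-{7-[(tert-butyldiphenylsilyl)oxy]heptyl}-5-iodo-4,6-dimethyl-2,3,7-trioxabicyclo[4.3.0]nonan-8-one
Product: 22 (1R,4S,6R)-4-{7-[(tert-butyldiphenylsilyl)oxy]heptyl}-4,6-dimethyl-2,3,7-trioxabicyclo[4.3.0]nonan-8-one
Conditions: Bu3SnH (2 equiv, 0.3 M), Et3B (0.2 equiv), air, toluene, 0 °C
Reagents that add atoms: none
Why: In this radical chain deiodination the stannane is used concentrated and cold so that hydrogen transfer to the C5 radical outruns its attack on the neighbouring O–O bond, and C5 becomes a plain methylene with no stereochemical consequence.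

Step 16
Reactants: 22 (1R,4S,6R)-4-{7-[(tert-butyldiphenylsilyl)oxy]heptyl}-4,6-dimethyl-2,3,7-trioxabicyclo[4.3.0]nonan-8-one
Product: 23 (1R,4S,6R)-4-(7-hydroxyheptyl)-4,6-dimethyl-2,3,7-trioxabicyclo[4.3.0]nonan-8-one
Conditions: HF·pyridine, pyridine, THF, 0 °C → rt
Reagents that add atoms: none
Why: Fluoride cleavage of the TBDPS ether with pyridine-buffered HF avoids the basicity of TBAF, so neither the lactone nor the C3–H next to the peroxide is exposed to base.

Step 17
Reactants: 23 (1R,4S,6R)-4-(7-hydroxyheptyl)-4,6-dimethyl-2,3,7-trioxabicyclo[4.3.0]nonan-8-one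
Product: 24 7-[(1R,4S,6R)-4,6-dimethyl-8-oxo-2,3,7-trioxabicyclo[4.3.0]nonan-4-yl]heptanal
Conditions: Dess–Martin periodinane, CH2Cl2, 0 °C → rt
Reagents that add atoms: none
Why: Dess–Martin oxidation of the primary alcohol to the C13 aldehyde is neutral and non-reducing, which the peroxy lactone should tolerate.

Step 18
Reactants: 24 7-[(1R,4S,6R)-4,6-dimethyl-8-oxo-2,3,7-trioxabicyclo[4.3.0]nonan-4-yl]heptanal, 25 diethyl cinnamylphosphonate
Product: 26 plakortolide Q, (1R,4S,6R)-4,6-dimethyl-4-[(7E,9E)-10-phenyldeca-7,9-dien-1-yl]-2,3,7-trioxabicyclo[4.3.0]nonan-8-one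
Conditions: 25 (1.3 equiv), LiHMDS (1.25 equiv), THF, −78 °C; then 24, −78 → 0 °C
Reagents that add atoms: none
Why: Horner–Wadsworth–Emmons olefination with the preformed lithio anion of the allylic phosphonate (no excess base) should form C13=C14 as the E alkene through reversible addition and elimination via the less hindered oxaphosphetane, while C15=C16 arrives E in the reagent and C3, C4 and C6 are untouched.

**Compound list**

1 | 6-bromohexan-1-ol | OCCCCCCBr | starting material
2 | [(6-bromohexyl)oxy](tert-butyl)diphenylsilane | BrCCCCCCO[Si](c1ccccc1)(c1ccccc1)C(C)(C)C | intermediate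
3 | (S)-2-methylglycidol, [(2S)-2-methyloxiran-2-yl]methanol | C[C@]1(CO)CO1 | starting material
4 | [(2R)-2-methyloxiran-2-yl]methyl 4-methylbenzenesulfonate | C[C@]1(COS(=O)(=O)c2ccc(C)cc2)CO1 | intermediate
5 | {6-[(tert-butyldiphenylsilyl)oxy]hexyl}magnesium bromide | Br[Mg]CCCCCCO[Si](c1ccccc1)(c1ccccc1)C(C)(C)C | intermediate
6 | (2R)-9-[(tert-butyldiphenylsilyl)oxy]-2-hydroxy-2-methylnonyl 4-methylbenzenesulfonate | C[C@](O)(COS(=O)(=O)c1ccc(C)cc1)CCCCCCCO[Si](c1ccccc1)(c1ccccc1)C(C)(C)C | intermediate
7 | (2R)-2-{7-[(tert-butyldiphenylsilyl)oxy]heptyl}-2-methyloxirane | C[C@@]1(CCCCCCCO[Si](c2ccccc2)(c2ccccc2)C(C)(C)C)CO1 | intermediate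
8 | (2S)-9-[(tert-butyldiphenylsilyl)oxy]-2-hydroperoxy-2-methylnonan-1-ol | C[C@](OO)(CCCCCCCO[Si](c1ccccc1)(c1ccccc1)C(C)(C)C)CO | intermediate
9 | 3-[(tert-butyldimethylsilyl)oxy]propanal | O=CCCO[Si](C)(C)C(C)(C)C | starting material
10 | isopropenylmagnesium bromide | CC(=C)[Mg]Br | starting material
11 | rac-1-[(tert-butyldimethylsilyl)oxy]-4-methylpent-4-en-3-ol | CC(=C)C(O)CCO[Si](C)(C)C(C)(C)C | intermediate
12 | (3S)-1-[(tert-butyldimethylsilyl)oxy]-4-methylpent-4-en-3-ol | O[C@@H](CCO[Si](C)(C)C(C)(C)C)C(C)=C | intermediate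
13 | (3S)-1-[(tert-butyldimethylsilyl)oxy]-4-methylpent-4-en-3-yl methanesulfonate | CS(=O)(=O)O[C@@H](CCO[Si](C)(C)C(C)(C)C)C(C)=C | intermediate
14 | (2S)-2-({(3R)-1-[(tert-butyldimethylsilyl)oxy]-4-methylpent-4-en-3-yl}peroxy)-9-[(tert-butyldiphenylsilyl)oxy]-2-methylnonan-1-ol | OC[C@](C)(CCCCCCCO[Si](c1ccccc1)(c1ccccc1)C(C)(C)C)OO[C@H](CCO[Si](C)(C)C(C)(C)C)C(C)=C | intermediate
15 | (2S)-2-({(3R)-1-[(tert-butyldimethylsilyl)oxy]-4-methylpent-4-en-3-yl}peroxy)-9-[(tert-butyldiphenylsilyl)oxy]-2-methylnonanal | O=C[C@](C)(CCCCCCCO[Si](c1ccccc1)(c1ccccc1)C(C)(C)C)OO[C@H](CCO[Si](C)(C)C(C)(C)C)C(C)=C | intermediate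
16 | (3S)-3-({(3R)-1-[(tert-butyldimethylsilyl)oxy]-4-methylpent-4-en-3-yl}peroxy)-10-[(tert-butyldiphenylsilyl)oxy]-3-methyldec-1-ene | C=C[C@](C)(CCCCCCCO[Si](c1ccccc1)(c1ccccc1)C(C)(C)C)OO[C@H](CCO[Si](C)(C)C(C)(C)C)C(C)=C | intermediate
17 | (3R,6S)-3-{2-[(tert-butyldimethylsilyl)oxy]ethyl}-6-{7-[(tert-butyldiphenylsilyl)oxy]heptyl}-4,6-dimethyl-3,6-dihydro-1,2-dioxine | C[C@]1(CCCCCCCO[Si](c2ccccc2)(c2ccccc2)C(C)(C)C)C=C(C)[C@@H](CCO[Si](C)(C)C(C)(C)C)OO1 | intermediate
18 | 2-[(3R,6S)-6-{7-[(tert-butyldiphenylsilyl)oxy]heptyl}-4,6-dimethyl-3,6-dihydro-1,2-dioxin-3-yl]ethan-1-ol | C[C@]1(CCCCCCCO[Si](c2ccccc2)(c2ccccc2)C(C)(C)C)C=C(C)[C@@H](CCO)OO1 | intermediate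
19 | 2-[(3R,6S)-6-{7-[(tert-butyldiphenylsilyl)oxy]heptyl}-4,6-dimethyl-3,6-dihydro-1,2-dioxin-3-yl]acetaldehyde | C[C@]1(CCCCCCCO[Si](c2ccccc2)(c2ccccc2)C(C)(C)C)C=C(C)[C@@H](CC=O)OO1 | intermediate
20 | 2-[(3R,6S)-6-{7-[(tert-butyldiphenylsilyl)oxy]heptyl}-4,6-dimethyl-3,6-dihydro-1,2-dioxin-3-yl]acetic acid | C[C@]1(CCCCCCCO[Si](c2ccccc2)(c2ccccc2)C(C)(C)C)C=C(C)[C@@H](CC(=O)O)OO1 | intermediate
21 | (1R,4S,5R,6S)-4-{7-[(tert-butyldiphenylsilyl)oxy]heptyl}-5-iodo-4,6-dimethyl-2,3,7-trioxabicyclo[4.3.0]nonan-8-one (cis-fused, iodine trans to the lactone oxygen) | C[C@]1(CCCCCCCO[Si](c2ccccc2)(c2ccccc2)C(C)(C)C)[C@H](I)[C@@]2(C)OC(=O)C[C@H]2OO1 | intermediate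
22 | (1R,4S,6R)-4-{7-[(tert-butyldiphenylsilyl)oxy]heptyl}-4,6-dimethyl-2,3,7-trioxabicyclo[4.3.0]nonan-8-one | C[C@]1(CCCCCCCO[Si](c2ccccc2)(c2ccccc2)C(C)(C)C)C[C@@]2(C)OC(=O)C[C@H]2OO1 | intermediate
23 | (1R,4S,6R)-4-(7-hydroxyheptyl)-4,6-dimethyl-2,3,7-trioxabicyclo[4.3.0]nonan-8-one | C[C@]1(CCCCCCCO)C[C@@]2(C)OC(=O)C[C@H]2OO1 | intermediate
24 | 7-[(1R,4S,6R)-4,6-dimethyl-8-oxo-2,3,7-trioxabicyclo[4.3.0]nonan-4-yl]heptanal | C[C@]1(CCCCCCC=O)C[C@@]2(C)OC(=O)C[C@H]2OO1 | intermediate
25 | diethyl cinnamylphosphonate, diethyl [(2E)-3-phenylprop-2-en-1-yl]phosphonate | CCOP(=O)(OCC)C/C=C/c1ccccc1 | starting material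
26 | plakortolide Q | C[C@]1(CCCCCC/C=C/C=C/c2ccccc2)C[C@@]2(C)OC(=O)C[C@H]2OO1 | target

**Count**

Total steps: 18. Longest linear sequence: 14 steps (1, 3, 4, 8–18 from 6-bromohexan-1-ol; the branches from 3 and from 9 are equally long).

**Steps most likely to fail**

Step 8 (peroxide alkylation). The hindered tertiary cesium peroxide may lose out to E2 elimination of the allylic mesylate or attack its methylene terminus (SN2′), and the mesylate may ionise with loss of configuration at C3. The fallback builds the two C–O bonds of the peroxide in the opposite order; it sets out from 13 (and uses 7) and returns at 14. Mesylate 13 is displaced by the small anion of 2-methoxyprop-2-yl hydroperoxide (CsOH, DMF, 0 °C; SN2 with inversion) to give tert-butyl({(3R)-3-[(2-methoxypropan-2-yl)peroxy]-4-methylpent-4-en-1-yl}oxy)dimethylsilane F1. Brief treatment with dilute aqueous acetic acid in THF hydrolyses the peroxyketal to (3R)-1-[(tert-butyldimethylsilyl)oxy]-3-hydroperoxy-4-methylpent-4-ene F2. This hydroperoxide then opens epoxide 7 at the tertiary carbon under acid catalysis (phosphomolybdic acid, Et2O), the alkyl hydroperoxide counterpart of step 4, again with inversion at C6, and gives 14 directly.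

Step 11 (ring-closing metathesis). The carbene may load only slowly on the vinyl group beside the quaternary C6, so that catalyst decomposition (including Ru-mediated O–O cleavage) and intermolecular metathesis overtake the slow closure to a trisubstituted alkene. The fallback is a relay ring-closing metathesis; it sets out from aldehyde 15 and returns at 17. Wittig reaction of 15 with the ylide from [2-(allyloxy)ethyl]triphenylphosphonium bromide (KHMDS, THF, −78 °C) gives the (Z)-3-(allyloxy)prop-1-enyl analogue of 16 F3. The catalyst then initiates at the unhindered terminal allyl ether, expels 2,5-dihydrofuran and is delivered as the C5 alkylidene directly next to C6, from where it closes onto the isopropenyl group to give 17.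

Step 18 (diene olefination). The phosphonate anion may act as a base on the peroxy lactone (β-elimination of the peroxide from the lactone enolate or Kornblum–DeLaMare opening at C3–H), and the E-selectivity at C13=C14 may be incomplete. The fallback replaces kinetic control under strong base by a weak-base olefination followed by thermodynamic isomerisation; it sets out from aldehyde 24 and returns at 26. Wittig reaction of 24 with cinnamyltriphenylphosphonium bromide under solid K2CO3/18-crown-6 in CH2Cl2 should give the diene as a mixture of 26 and its (13Z,15E)-isomer F4. A catalytic amount of iodine in CH2Cl2 under ambient light then equilibrates the mixture to the conjugated (E,E)-diene 26, conditions that do not affect a dialkyl peroxide.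

**Further compounds**

F1 | step 8 | tert-butyl({(3R)-3-[(2-methoxypropan-2-yl)peroxy]-4-methylpent-4-en-1-yl}oxy)dimethylsilane | COC(C)(C)OO[C@H](CCO[Si](C)(C)C(C)(C)C)C(C)=C
F2 | step 8 | (3R)-1-[(tert-butyldimethylsilyl)oxy]-3-hydroperoxy-4-methylpent-4-ene | OO[C@H](CCO[Si](C)(C)C(C)(C)C)C(C)=C
F3 | step 11 | (Z)-3-(allyloxy)prop-1-enyl analogue of 16 (relay substrate) | C=CCOC/C=C\[C@](C)(CCCCCCCO[Si](c1ccccc1)(c1ccccc1)C(C)(C)C)OO[C@H](CCO[Si](C)(C)C(C)(C)C)C(C)=C
F4 | step 18 | (13Z,15E)-isomer of plakortolide Q | C[C@]1(CCCCCC/C=C\C=C\c2ccccc2)C[C@@]2(C)OC(=O)C[C@H]2OO1
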